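**Retrosynthetic overview**
- The target is an aryltetralin: C1 carries pendant ring C, C2 and C3 carry the CH2OH groups, C4 is the CH2, ring A is the fused arene (C4a to C8a) and ring B the carbocycle. It is traced back, through debenzylation of the two phenols and hydride opening of a temporary trans-fused γ-lactone that ties the C2 and C3 carbinol carbons, to an aryltetralin lactone.
- Ring B is disconnected at C1–C8a and C1–C2. A one-flask aldol/Friedel–Crafts annulation joins an (S)-β-(arylmethyl)-γ-butyrolactone with one stereocenter to O-benzylvanillin: the aldol makes C1–C2, then the C1 cation is arylated by ring A, which closes ring B and sets C2 and C1 from C3.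
- Enabling feature: the para oxygen of ring C makes the C1 cation a quinone-methide-like oxocarbenium ion. Ring A is a 3,4,5-trioxygenated benzyl ring whose two free ortho carbons are equivalent and each para to a methoxy group, so the closure has only one possible site.
- The lactone comes from O-benzylsyringaldehyde and dimethyl succinate by Stobbe condensation, rhodium-catalysed asymmetric hydrogenation (sets C3) and ester-selective reduction with lactonization.
- Ring order: the temporary lactone ring first, ring B second; the lactone ring is opened again at the end.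

Key step: step 4

Remark on the chemistry (assumption): the (R,R) antipode of the bisphospholane ligand is taken to give the (S)-configured succinate half-ester, by analogy with the behaviour of this catalyst family towards itaconates. If a rotation or chiral HPLC check shows the opposite sense, the equally available (S,S) antipode is used.

**Step 1**
Reactants: 1 4-(benzyloxy)-3,5-dimethoxybenzaldehyde; 2 dimethyl succinate
Product: 3 (E)-4-[4-(benzyloxy)-3,5-dimethoxyphenyl]-3-(methoxycarbonyl)but-3-enoic acid
Conditions: NaOMe (2.2 equiv), MeOH, reflux; then aq. HCl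
Reagents that add atoms: none
Why: Stobbe condensation of a non-enolizable aldehyde with a succinic diester, which should deliver the itaconate-type half-ester with the ester conjugated, the carboxyl group on the CH2 arm and the E alkene (aryl trans to CO2Me) favoured.

**Step 2**
Reactants: 3 (E)-4-[4-(benzyloxy)-3,5-dimethoxyphenyl]-3-(methoxycarbonyl)but-3-enoic acid
Product: 4 (3S)-4-[4-(benzyloxy)-3,5-dimethoxyphenyl]-3-(methoxycarbonyl)butanoic acid
Conditions: [Rh(cod)((R,R)-Et-DuPhos)]BF4 (0.5 mol%), H2 (5 bar), NaOMe (0.1 equiv), MeOH, 20 °C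
Reagents that add atoms: none
Why: Rhodium-catalysed asymmetric hydrogenation of a Stobbe-derived itaconate half-ester: the carboxylate chelates the metal and the C2-symmetric bisphospholane directs H2 to one alkene face, which sets the future C3 stereocenter; the homogeneous catalyst should leave the benzyl ether intact.

**Step 3**
Reactants: 4 (3S)-4-[4-(benzyloxy)-3,5-dimethoxyphenyl]-3-(methoxycarbonyl)butanoic acid
Product: 6 (4S)-4-{[4-(benzyloxy)-3,5-dimethoxyphenyl]methyl}oxolan-2-one, via hydroxy acid 5 (not isolated)
Conditions: LiBH4 (2.5 equiv), THF, 0 → 20 °C; then 2 M HCl, 20 °C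
Reagents that add atoms: none
Why: Chemoselective borohydride reduction (the ester is reduced, the lithium carboxylate is not) followed by acid-induced γ-lactonization; the stereocenter is not touched.

**Step 4**
Reactants: 6 (4S)-4-{[4-(benzyloxy)-3,5-dimethoxyphenyl]methyl}oxolan-2-one; 7 4-(benzyloxy)-3-methoxybenzaldehyde
Product: 9 (3aS,9R,9aS)-7-(benzyloxy)-9-[4-(benzyloxy)-3-methoxyphenyl]-6,8-dimethoxy-3a,4,9,9a-tetrahydronaphtho[2,3-c]furan-1(3H)-one, via aldol carbinol 8 (not isolated)
Conditions: LiN(iPr)2 (1.1 equiv), THF, −78 °C; then 7 (1.0 equiv), −78 °C; then CF3CO2H (20 equiv), CH2Cl2, −78 → 20 °C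
Reagents that add atoms: none
Why: The lithium enolate of 6 adds to aldehyde 7 on the face anti to the C3 arylmethyl group (aldol addition, 1,2-induction in the planar five-membered enolate), which sets C2 trans to C3; the carbinol configuration of 8 does not matter because ionization erases it. Trifluoroacetic acid then ionizes the benzylic carbinol to a cation that the para benzyloxy group of ring C stabilizes as a quinone-methide-like oxocarbenium ion, and an ortho carbon of ring A attacks it in an intramolecular Friedel–Crafts alkylation; the closest known reaction type is the acid-induced cyclization of α-(aryl-hydroxymethyl)-β-benzyl-γ-butyrolactones to aryltetralin lactones. Ring B closes in the 6-exo-trig mode with respect to the exocyclic C1=C(aryl) bond of the cation, through a chair-like transition state. C1 is controlled by C2: allylic strain should hold the C2–H bond in the plane of the cation and the tether through C3 and C4 lets ring A reach only one face, which places the C1 aryl group trans to the C2 carbonyl substituent. The step needs arylation to outrun proton loss to the arylidene lactone and needs a single site of attack; the first is secured by the nucleophilicity of ring A (the attacking carbon is para to one methoxy group and ortho to the other), the second by the equivalence of its two free ortho carbons.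

**Step 5**
Reactants: 9 (3aS,9R,9aS)-7-(benzyloxy)-9-[4-(benzyloxy)-3-methoxyphenyl]-6,8-dimethoxy-3a,4,9,9a-tetrahydronaphtho[2,3-c]furan-1(3H)-one
Product: 10 [(1R,2S,3S)-7-(benzyloxy)-1-[4-(benzyloxy)-3-methoxyphenyl]-6,8-dimethoxy-1,2,3,4-tetrahydronaphthalene-2,3-diyl]dimethanol
Conditions: LiAlH4 (1.5 equiv), THF, 0 → 20 °C; aqueous work-up
Reagents that add atoms: none
Why: Hydride reduction of the lactone to the 1,4-diol; carbonyl addition should be faster than enolization at C2, so the trans arrangement is kept and the benzyl ethers are inert.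

**Step 6**
Reactants: 10 [(1R,2S,3S)-7-(benzyloxy)-1-[4-(benzyloxy)-3-methoxyphenyl]-6,8-dimethoxy-1,2,3,4-tetrahydronaphthalene-2,3-diyl]dimethanol
Product: 11 [(1R,2S,3S)-7-hydroxy-1-(4-hydroxy-3-methoxyphenyl)-6,8-dimethoxy-1,2,3,4-tetrahydronaphthalene-2,3-diyl]dimethanol
Conditions: H2 (1 bar), 10% Pd/C, MeOH/EtOAc, 20 °C
Reagents that add atoms: none
Why: Catalytic hydrogenolysis of both aryl benzyl ethers; the C–C framework, the primary alcohols and the three stereocenters are not affected.

**Compound list**
1 | 4-(benzyloxy)-3,5-dimethoxybenzaldehyde (O-benzylsyringaldehyde) | COc1cc(C=O)cc(OC)c1OCc1ccccc1 | starting material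
2 | dimethyl succinate | COC(=O)CCC(=O)OC | starting material
3 | (E)-4-[4-(benzyloxy)-3,5-dimethoxyphenyl]-3-(methoxycarbonyl)but-3-enoic acid | OC(=O)C/C(C(=O)OC)=C\c1cc(OC)c(OCc2ccccc2)c(OC)c1 | intermediate
4 | (3S)-4-[4-(benzyloxy)-3,5-dimethoxyphenyl]-3-(methoxycarbonyl)butanoic acid | COC(=O)[C@@H](Cc1cc(OC)c(OCc2ccccc2)c(OC)c1)CC(=O)O | intermediate
5 | (3S)-4-[4-(benzyloxy)-3,5-dimethoxyphenyl]-3-(hydroxymethyl)butanoic acid (present as its lithium salt) | OC[C@@H](Cc1cc(OC)c(OCc2ccccc2)c(OC)c1)CC(=O)O | intermediate (not isolated)
6 | (4S)-4-{[4-(benzyloxy)-3,5-dimethoxyphenyl]methyl}oxolan-2-one | O=C1C[C@H](Cc2cc(OC)c(OCc3ccccc3)c(OC)c2)CO1 | intermediate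
7 | 4-(benzyloxy)-3-methoxybenzaldehyde (O-benzylvanillin) | COc1cc(C=O)ccc1OCc1ccccc1 | starting material
8 | (3R,4S)-3-{[4-(benzyloxy)-3-methoxyphenyl](hydroxy)methyl}-4-{[4-(benzyloxy)-3,5-dimethoxyphenyl]methyl}oxolan-2-one, both carbinol epimers | COc1cc(C(O)[C@@H]2C(=O)OC[C@H]2Cc2cc(OC)c(OCc3ccccc3)c(OC)c2)ccc1OCc1ccccc1 | intermediate (not isolated)
9 | (3aS,9R,9aS)-7-(benzyloxy)-9-[4-(benzyloxy)-3-methoxyphenyl]-6,8-dimethoxy-3a,4,9,9a-tetrahydronaphtho[2,3-c]furan-1(3H)-one | COc1cc([C@@H]2c3c(cc(OC)c(OCc4ccccc4)c3OC)C[C@H](CO5)[C@H]2C5=O)ccc1OCc1ccccc1 | intermediate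
10 | [(1R,2S,3S)-7-(benzyloxy)-1-[4-(benzyloxy)-3-methoxyphenyl]-6,8-dimethoxy-1,2,3,4-tetrahydronaphthalene-2,3-diyl]dimethanol | COc1cc([C@@H]2c3c(cc(OC)c(OCc4ccccc4)c3OC)C[C@H](CO)[C@H]2CO)ccc1OCc1ccccc1 | intermediate
11 | [(1R,2S,3S)-7-hydroxy-1-(4-hydroxy-3-methoxyphenyl)-6,8-dimethoxy-1,2,3,4-tetrahydronaphthalene-2,3-diyl]dimethanol | COc1cc([C@@H]2c3c(cc(OC)c(O)c3OC)C[C@H](CO)[C@H]2CO)ccc1O | target

**Step count and risks**
Total step count: 6. Longest linear sequence: 6 steps (1 → 11).

Steps most likely to fail:

1. Step 4. After ionization the cation may lose the C2 proton to give the conjugated arylidene lactone faster than ring A attacks. The peri methoxy group at C8 may also erode the facial preference at C1 while ring B is locked by the trans-fused lactone. The fallback moves the ring closure to the flexible triol oxidation level and sets out from 8: the aldol stage of step 4 is quenched with aqueous NH4Cl and 8 is isolated. LiAlH4 in THF at 0 °C should reduce the lactone to (2S,3S)-2-{[4-(benzyloxy)-3-methoxyphenyl](hydroxy)methyl}-3-{[4-(benzyloxy)-3,5-dimethoxyphenyl]methyl}butane-1,4-diol F1. BF3·OEt2 in CH2Cl2 at 0 °C then ionizes the benzylic carbinol. The cation is expected to be trapped reversibly by the hydroxymethyl group on C3 as the cyclic ether {(3S,4S)-2-[4-(benzyloxy)-3-methoxyphenyl]-4-{[4-(benzyloxy)-3,5-dimethoxyphenyl]methyl}oxolan-3-yl}methanol F2. This ether reopens under the same acid and is arylated by ring A, the known acid-induced isomerization of 2-aryl-tetrahydrofuran lignans to aryltetralins. Without a carbonyl group at C2 elimination has no conjugation to gain and ring B is free to relax. The route is rejoined at 10.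

2. Step 2. The hydrogenation may run with insufficient facial discrimination, or with the opposite sense, for example through the E/Z mixture or weak carboxylate binding of this hindered substrate. The fallback replaces asymmetric catalysis by classical resolution and sets out from 3. Hydrogenation with the achiral catalyst [Rh(cod)(dppb)]BF4 under H2 in MeOH should give racemic 4-[4-(benzyloxy)-3,5-dimethoxyphenyl]-3-(methoxycarbonyl)butanoic acid F3 without loss of the benzyl ether. Crystallization with 1-phenylethylamine of the appropriate handedness from ethanol should give the diastereomerically pure salt 1-phenylethylammonium (3S)-4-[4-(benzyloxy)-3,5-dimethoxyphenyl]-3-(methoxycarbonyl)butanoate F4; the amine enantiomer taken is that with which the salt of the (S)-acid proves the less soluble one. Acidification with dilute HCl returns the route to 4.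

3. Step 3. Acyloxyborane species formed from the free acid may reduce the carboxyl group as well, so that chemoselectivity is lost and over-reduction sets in. The fallback accepts exhaustive reduction and restores the lactone by a regioselective oxidation; it sets out from 4. LiAlH4 in THF should give (2S)-2-{[4-(benzyloxy)-3,5-dimethoxyphenyl]methyl}butane-1,4-diol F5. Ag2CO3 on Celite in refluxing toluene should oxidize the less hindered primary alcohol, the one remote from the branch, and the lactol is oxidized on to the β-substituted lactone (the known oxidative lactonization of 2-substituted butane-1,4-diols). The route is rejoined at 6.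

**Further compounds**
F1 | step 4 | (2S,3S)-2-{[4-(benzyloxy)-3-methoxyphenyl](hydroxy)methyl}-3-{[4-(benzyloxy)-3,5-dimethoxyphenyl]methyl}butane-1,4-diol, both carbinol epimers | COc1cc(C(O)[C@H](CO)[C@@H](CO)Cc2cc(OC)c(OCc3ccccc3)c(OC)c2)ccc1OCc1ccccc1
F2 | step 4 | {(3S,4S)-2-[4-(benzyloxy)-3-methoxyphenyl]-4-{[4-(benzyloxy)-3,5-dimethoxyphenyl]methyl}oxolan-3-yl}methanol, both epimers at the aryl-bearing carbon | COc1cc(C2OC[C@@H](Cc3cc(OC)c(OCc4ccccc4)c(OC)c3)[C@H]2CO)ccc1OCc1ccccc1
F3 | step 2 | racemic 4-[4-(benzyloxy)-3,5-dimethoxyphenyl]-3-(methoxycarbonyl)butanoic acid | COC(=O)C(Cc1cc(OC)c(OCc2ccccc2)c(OC)c1)CC(=O)O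
F4 | step 2 | 1-phenylethylammonium (3S)-4-[4-(benzyloxy)-3,5-dimethoxyphenyl]-3-(methoxycarbonyl)butanoate (the structure does not show the hand of the amine) | COC(=O)[C@@H](Cc1cc(OC)c(OCc2ccccc2)c(OC)c1)CC(=O)[O-].CC([NH3+])c1ccccc1
F5 | step 3 | (2S)-2-{[4-(benzyloxy)-3,5-dimethoxyphenyl]methyl}butane-1,4-diol | OCC[C@H](Cc1cc(OC)c(OCc2ccccc2)c(OC)c1)CO
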